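Ring A carries C1-OH beside C2-OAr and a second oxygen at C4, para to C1. This pattern lets ring A be assembled from two three-carbon pieces. C6-C1-C2 comes from an aryloxyacetone that already holds ring B (C6' bromine installed, C4' oxygen benzyl-masked), and C3-C4-C5 comes from nitromalonaldehyde. One double aldol condensation forms C2-C3 and C5-C6, aromatises ring A and delivers the whole diaryl ether with C1-OH free and C4 as nitro, so the ring A oxygens are differentiated from the outset. Capping C1, converting nitro into OH and unmasking C4'-OH then let two phenols steer four brominations to C3, C5, C3' and C5'.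

Key step: step 4

Atom labels: ring A = C1(OH), C2(OAr), C3(Br), C4(OH), C5(Br), C6(H). Ring B = C1'(O), C2'(H), C3'(Br), C4'(OH), C5'(Br), C6'(Br). The target has no stereocentre.

Assumption: sodium nitromalonaldehyde is drawn as the anhydrous salt although it is isolated and weighed as the monohydrate. It is sensitive to impact and heat, so it is made in small batches behind a shield and used promptly.

Step 1
Reactants: 1 4-(benzyloxy)phenol
Product: 2 4-(benzyloxy)-2-bromophenol
Conditions: NBS (1.0 equiv), MeCN, 0 °C to rt, dark
Reagents that add atoms: N-bromosuccinimide, O=C1CCC(=O)N1Br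
Why: Electrophilic aromatic bromination, in which the free hydroxyl is the strongest donor and its para position is occupied, so one equivalent of NBS in a polar solvent in the dark should give the single ortho bromide (the future C6'-Br) without radical attack on the benzylic CH2.

Step 2
Reactants: 2 4-(benzyloxy)-2-bromophenol; 3 chloroacetone
Product: 4 1-[4-(benzyloxy)-2-bromophenoxy]propan-2-one
Conditions: K2CO3 (1.5 equiv), acetone, reflux
Reagents that add atoms: none
Why: Williamson ether synthesis, in which the phenoxide displaces chloride from the SN2-activated alpha-halo ketone, a standard entry to aryloxyacetones, while the weak base keeps aldol self-condensation of the product low.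

Step 3
Reactants: 5 mucobromic acid
Product: 6 sodium nitromalonaldehyde Na[O2NC(CHO)2] (isolated as monohydrate)
Conditions: NaNO2 (4 equiv), H2O/EtOH, 50-55 °C, efficient hood; cool to 0 °C, filter, recrystallise from aq EtOH, air-dry at rt only
Reagents that add atoms: sodium nitrite, [Na+].[O-]N=O; water, O
Why: Established nitrite degradation of mucobromic acid, in which nitrite replaces the bromide on the carbon next to the formyl group by addition-elimination, the second bromide is hydrolysed and CO2 is lost, leaving the resonance-stabilised dialdehyde anion that crystallises as its sodium salt.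

Step 4
Reactants: 4 1-[4-(benzyloxy)-2-bromophenoxy]propan-2-one; 6 sodium nitromalonaldehyde
Product: 8 2-[4-(benzyloxy)-2-bromophenoxy]-4-nitrophenol, via open-chain enone salt 7 (not isolated)
Conditions: 6 (1.5 equiv), NaOH (1.1 equiv, 1 M aq), EtOH/H2O, N2, 0 °C to rt, 4 added slowly in EtOH, 24-48 h; then 1 M HCl to pH 3
Reagents that add atoms: none
Why: Hydroxide first removes a proton from the more acidic OCH2 carbon of 4, the enolate adds to one formyl group of 6 and water is lost, giving the charge-delocalised open-chain salt 7, whose C2=C3 geometry can equilibrate to the form with the acetyl group and the nitro-bearing carbon on the same side. The methyl-side enolate of 7 then attacks the remaining formyl group in a 6-(enolendo)-exo-trig aldol closure of ring A, and a second dehydration plus tautomerisation gives the aromatic 4-nitrophenolate, an irreversible sink that pulls the reversible aldol steps forward. The nearest precedent class is the long-known ring synthesis of 4-nitrophenols from this dialdehyde salt and ketones enolisable on both sides, where unsymmetrical methyl ketones of type RCH2COCH3 place R at the 2-position. In atom terms C1 derives from the C=O carbon, C2 from OCH2, C6 from CH3, and C3, C4 and C5 from the formyl, nitro-bearing and formyl carbons of 6, and no stereocentre arises. Constitution is not in question because ring closure consumes both alpha carbons, so the only selectivity needed is cross- over self-condensation, secured by 6 being non-enolisable and in excess while 4 is fed in slowly. The aryl bromide, the benzyl ether and the aryl-oxygen bonds are inert to cold dilute NaOH.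

Step 5
Reactants: 8 2-[4-(benzyloxy)-2-bromophenoxy]-4-nitrophenol
Product: 9 4-(benzyloxy)-2-bromo-1-(2-methoxy-5-nitrophenoxy)benzene
Conditions: MeI (1.5 equiv), K2CO3 (1.5 equiv), DMF, rt
Reagents that add atoms: iodomethane, CI
Why: Williamson O-methylation, in which the acidic 4-nitrophenol is fully ionised by K2CO3 and is the only nucleophilic site, and the electron-rich ring B cannot accept a Smiles-type aryl shift, so C1-O is capped as the methyl ether that later keeps bromine away from C6.

Step 6
Reactants: 9 4-(benzyloxy)-2-bromo-1-(2-methoxy-5-nitrophenoxy)benzene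
Product: 10 3-[4-(benzyloxy)-2-bromophenoxy]-4-methoxyaniline
Conditions: Fe powder (5 equiv), NH4Cl, EtOH/H2O, 80 °C
Reagents that add atoms: none
Why: Bechamp-type iron reduction, in which stepwise electron and proton transfer at the metal surface takes nitro to amine under near-neutral conditions that spare the aryl bromide and the benzyl ether, both of which catalytic hydrogenation would endanger.

Step 7
Reactants: 10 3-[4-(benzyloxy)-2-bromophenoxy]-4-methoxyaniline
Product: 12 3-[4-(benzyloxy)-2-bromophenoxy]-4-methoxyphenol, via arenediazonium tetrafluoroborate 11 (not isolated)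
Conditions: t-BuONO (1.05 equiv), 48% aq HBF4 (2.5 equiv), MeCN, 0 °C; then Cu(NO3)2·3H2O (30 equiv) in H2O, Cu2O (1 equiv), rt
Reagents that add atoms: water, O; tert-butyl nitrite, CC(C)(C)ON=O (nitrogen of 11); tetrafluoroboric acid, [H+].F[B-](F)(F)F (counter-ion of 11)
Why: Diazotisation followed by copper-mediated hydroxydediazoniation (Sandmeyer-type radical process), in which monovalent copper reduces 11 to the aryl radical with loss of N2 and hydrated divalent copper transfers OH to it at room temperature, a sequence well established for amino diaryl ethers that avoids the boiling acid which would threaten the benzyl ether.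

Step 8
Reactants: 12 3-[4-(benzyloxy)-2-bromophenoxy]-4-methoxyphenol
Product: 13 3-(2-bromo-4-hydroxyphenoxy)-4-methoxyphenol
Conditions: BCl3 (3 equiv), pentamethylbenzene (3 equiv), CH2Cl2, -78 °C; then H2O
Reagents that add atoms: none
Why: Lewis-acid benzyl ether cleavage with a non-basic cation scavenger, in which the benzyl cation is trapped by Friedel-Crafts alkylation of pentamethylbenzene instead of the electron-rich rings, and at -78 °C the aryl methyl ether, the diaryl ether and the aryl bromide stay intact.

Step 9
Reactants: 13 3-(2-bromo-4-hydroxyphenoxy)-4-methoxyphenol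
Product: 14 2,6-dibromo-4-methoxy-3-(2,3,5-tribromo-4-hydroxyphenoxy)phenol
Conditions: Br2 (4.1 equiv), anhydrous AcOH, rt, dark; aq NaHSO3 quench
Reagents that add atoms: bromine, BrBr
Why: Phenol-directed electrophilic aromatic bromination, in which C4-OH (reinforced by C2-OAr) activates C3 and C5 and C4'-OH activates C3' and C5', whereas C6 and C2' lie meta to the phenols and are served only by ether oxygens, so four equivalents should stop at the pentabromide.

Step 10
Reactants: 14 2,6-dibromo-4-methoxy-3-(2,3,5-tribromo-4-hydroxyphenoxy)phenol
Product: 15 3,5-dibromo-2-(2,3,5-tribromo-4-hydroxyphenoxy)benzene-1,4-diol (target)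
Conditions: BBr3 (5 equiv), CH2Cl2, -78 °C to rt; ice-water, work-up under N2
Reagents that add atoms: none
Why: BBr3 aryl methyl ether cleavage (boron-oxygen complexation, then SN2 attack of bromide on the methyl group), which leaves diaryl ether and aryl bromides untouched and, being acidic, avoids both aerial oxidation of the hydroquinone and base-induced Smiles-type migration of the now electron-poor ring B.

Compound list
1 | 4-(benzyloxy)phenol | Oc1ccc(OCc2ccccc2)cc1 | starting material
2 | 4-(benzyloxy)-2-bromophenol | Oc1ccc(OCc2ccccc2)cc1Br | intermediate
3 | chloroacetone | CC(=O)CCl | starting material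
4 | 1-[4-(benzyloxy)-2-bromophenoxy]propan-2-one | CC(=O)COc1ccc(OCc2ccccc2)cc1Br | intermediate
5 | mucobromic acid, (2Z)-2,3-dibromo-4-oxobut-2-enoic acid | OC(=O)/C(Br)=C(/Br)C=O | starting material
6 | sodium nitromalonaldehyde, Na[O2NC(CHO)2] (handled as monohydrate) | [Na+].O=C[C-](C=O)[N+](=O)[O-] | intermediate
7 | sodium salt of (3E)-4-[4-(benzyloxy)-2-bromophenoxy]-2-nitro-5-oxohex-3-enal (not isolated) | [Na+].CC(=O)/C(Oc1ccc(OCc2ccccc2)cc1Br)=C\[C-](C=O)[N+](=O)[O-] | intermediate
8 | 2-[4-(benzyloxy)-2-bromophenoxy]-4-nitrophenol | Oc1ccc([N+](=O)[O-])cc1Oc1ccc(OCc2ccccc2)cc1Br | intermediate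
9 | 4-(benzyloxy)-2-bromo-1-(2-methoxy-5-nitrophenoxy)benzene | COc1ccc([N+](=O)[O-])cc1Oc1ccc(OCc2ccccc2)cc1Br | intermediate
10 | 3-[4-(benzyloxy)-2-bromophenoxy]-4-methoxyaniline | COc1ccc(N)cc1Oc1ccc(OCc2ccccc2)cc1Br | intermediate
11 | 3-[4-(benzyloxy)-2-bromophenoxy]-4-methoxybenzenediazonium tetrafluoroborate (not isolated) | COc1ccc([N+]#N)cc1Oc1ccc(OCc2ccccc2)cc1Br.F[B-](F)(F)F | intermediate
12 | 3-[4-(benzyloxy)-2-bromophenoxy]-4-methoxyphenol | COc1ccc(O)cc1Oc1ccc(OCc2ccccc2)cc1Br | intermediate
13 | 3-(2-bromo-4-hydroxyphenoxy)-4-methoxyphenol | COc1ccc(O)cc1Oc1ccc(O)cc1Br | intermediate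
14 | 2,6-dibromo-4-methoxy-3-(2,3,5-tribromo-4-hydroxyphenoxy)phenol | COc1cc(Br)c(O)c(Br)c1Oc1cc(Br)c(O)c(Br)c1Br | intermediate
15 | 3,5-dibromo-2-(2,3,5-tribromo-4-hydroxyphenoxy)benzene-1,4-diol | Oc1cc(Br)c(O)c(Br)c1Oc1cc(Br)c(O)c(Br)c1Br | target

Total step count: 10. Longest linear sequence: 9 (steps 1, 2, 4, 5, 6, 7, 8, 9, 10). Step 3 is a one-step side branch.

Steps most likely to fail

Step 4. Self-aldolisation of the ketone, sluggish addition to the charge-delocalised formyl groups, base-induced decay of the dialdehyde salt and poor solubility of the lipophilic ketone in the aqueous medium may together outrun the ring-closing second condensation. In that case ring A would be bought rather than built. Setting out from 2, a Chan-Lam O-arylation would make the C2-O bond directly, using commercial (2-methoxy-5-nitrophenyl)boronic acid, Cu(OAc)2, pyridine and 4 Å molecular sieves in CH2Cl2 under air at rt. It comes back to the route at 9. The aryl bromide is inert under these oxidative copper conditions, and the detour creates no compound outside the list (F0).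

Step 7. Three processes can drain material here:
- hydrogen abstraction by the aryl radical, which loses the nitrogen function without oxygen uptake;
- azo coupling between unreacted diazonium ion and the electron-rich phenol as it forms;
- oxidation of the product by divalent copper.

The C-O bond would then be made by way of boron. Setting out from 10, a metal-free Sandmeyer-type borylation (t-BuONO, B2pin2, MeCN, rt) should give 2-{3-[4-(benzyloxy)-2-bromophenoxy]-4-methoxyphenyl}-4,4,5,5-tetramethyl-1,3,2-dioxaborolane F1. Oxidation of its C-B bond (30% H2O2, NaOH, THF/H2O, 0 °C) comes back to the route at 12. No free phenol is present while diazonium ions exist, which removes the coupling pathway.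

Step 9. Three things can turn four simultaneous brominations into an inseparable mixture:
- stalling at the crowded positions C3 (between OH and OAr) and C5' (between OH and Br);
- continued bromination at C6 or C2' once reagent is in local excess;
- ipso attack para to the phenols with oxidative loss of an ether substituent.

The halogenation would then be divided by ring, setting out from 12, where only ring A carries a free phenol.
- Br2 (2 equiv, CH2Cl2, 0 °C) should give 3-[4-(benzyloxy)-2-bromophenoxy]-2,6-dibromo-4-methoxyphenol F2.
- BCl3 and pentamethylbenzene (CH2Cl2, -78 °C) then free 2,6-dibromo-3-(2-bromo-4-hydroxyphenoxy)-4-methoxyphenol F3.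
- A second two-fold bromination (Br2, 2 equiv, AcOH, rt), now confined to ring B, comes back to the route at 14.

Each stage can be purified and checked separately.

Further compounds
F0 | step 4 | none | none
F1 | step 7 | 2-{3-[4-(benzyloxy)-2-bromophenoxy]-4-methoxyphenyl}-4,4,5,5-tetramethyl-1,3,2-dioxaborolane | COc1ccc(B2OC(C)(C)C(C)(C)O2)cc1Oc1ccc(OCc2ccccc2)cc1Br
F2 | step 9 | 3-[4-(benzyloxy)-2-bromophenoxy]-2,6-dibromo-4-methoxyphenol | COc1cc(Br)c(O)c(Br)c1Oc1ccc(OCc2ccccc2)cc1Br
F3 | step 9 | 2,6-dibromo-3-(2-bromo-4-hydroxyphenoxy)-4-methoxyphenol | COc1cc(Br)c(O)c(Br)c1Oc1ccc(O)cc1Br
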